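The target is the endo Diels–Alder homodimer of a labda-8(17),12E,14-trien-18-ol. The plan rests on unzipping the decalin of the dienophile-derived half (C1–C10) to an (E,E)-farnesyl-type chain that ends in a 3,4-epoxy-18-ol, attached through C11 to an otherwise complete cyclohexene–labdane core. One titanocene(III) radical cascade then closes ring A (C4–C5) and, last, ring B (C9–C10), setting C4, C5, C9 and C10. It exploits the exocyclic C8=C17 methylene flanking C9, the natural exit of such a cascade, and the C18 carbinol on C4, whose allylic-alcohol precursor allows the Sharpless epoxidation that fixes the absolute sense of folding.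

Key step: step 13

Remark: labdane numbering is used; unprimed atoms (C1–C20) belong to the half completed last, primed atoms (C1'–C20') to the half made first; the cyclohexene consists of C14, C15, C15', C14', C13' and C12'.

Step 1
Reactants: 1 3-methyl-3-sulfolene; 2 (2E,6E)-farnesyl bromide
Product: 3 2-farnesyl-3-methyl-3-sulfolene (racemic at C2)
Conditions: LiHMDS, THF/HMPA, −78 °C (base added to the mixture of 1 and 2)
Reagents that add atoms: none
Why: α-Sulfonyl carbanion alkylation of a 3-sulfolene (masked isoprene): deprotonation at C2 gives the allyl anion that keeps charge off the methyl-bearing carbon, and in situ SN2 trapping by the allylic bromide places the chain next to the ring methyl; the racemic centre is erased in step 3.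

Step 2
Reactants: 3 2-farnesyl-3-methyl-3-sulfolene
Product: 4 ω-(E)-hydroxy sulfolene
Conditions: SeO2 (cat.), t-BuOOH, salicylic acid (cat.), CH2Cl2, rt
Reagents that add atoms: selenium dioxide O=[Se]=O (catalytic oxygen carrier); tert-butyl hydroperoxide CC(C)(C)OO (terminal oxidant)
Why: Catalytic SeO2 allylic oxidation (ene reaction then [2,3]-shift) should attack the electron-rich terminal isopropylidene and give the (E)-allylic alcohol, the sulfolene alkene being deactivated.

Step 3
Reactants: 4 ω-(E)-hydroxy sulfolene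
Product: 5 (2E,6E,10E,13E)-pentaenol
Conditions: toluene, pyridine, 110 °C
Reagents that add atoms: none
Why: Thermal cheletropic extrusion of SO2, in which the C2 substituent rotates outward so that the 3-methyl-1,3-diene should form as the E isomer.

Step 4
Reactants: 5 pentaenol
Product: 6 (2S,3S)-epoxy alcohol
Conditions: Ti(Oi-Pr)4, L-(+)-diethyl tartrate, t-BuOOH, 4 Å MS, CH2Cl2, −20 °C
Reagents that add atoms: tert-butyl hydroperoxide CC(C)(C)OO
Why: Sharpless asymmetric epoxidation touches only the allylic-alcohol alkene among five C=C bonds, and the L-(+)-tartrate catalyst delivers oxygen to the face that gives the (2S,3S)-epoxide.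

Step 5
Reactants: 6 (2S,3S)-epoxy alcohol
Product: 7 labda-8(17),12E,14-triene-3β,18-diol
Conditions: Cp2TiCl2 (2.5 equiv), Mn dust, THF, rt, 5 mM; cold 1 M HCl work-up
Reagents that add atoms: none
Why: Titanocene(III)-mediated radical epoxypolyene cyclization: opening at C4'–O gives a tertiary radical that closes rings A' and B' by two 6-endo additions through a chair–chair array in which the equatorial C3' O–Ti group (from step 4) fixes the absolute folding (5'α-H, 10'β-CH3, 9'α-H), the larger oxymethyl on C4' should go equatorial, Ti-mediated β-hydride loss from C17' gives the exocyclic alkene, and the 12'E-diene is out of reach of the C8' radical (only 4-exo or 5-endo modes).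

Step 6
Reactants: 7 labda-8(17),12E,14-triene-3β,18-diol
Product: 8 3β,18-O-isopropylidene diene
Conditions: 2,2-dimethoxypropane, PPTS (cat.), CH2Cl2, rt
Reagents that add atoms: 2,2-dimethoxypropane COC(C)(C)OC
Why: Acid-catalysed transacetalization of the diequatorial 1,3-diol to a trans-fused 1,3-dioxane masks the diol, which would otherwise bind titanium in step 12.

Step 7
Reactants: 8 3β,18-O-isopropylidene diene; 9 acrolein
Product: 10 cis-(14S,12'S)-cyclohexene carbaldehyde
Conditions: (5R)-5-benzyl-2,2,3-trimethylimidazolidin-4-one·HCl (20 mol %), CH3NO2/H2O (95:5), rt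
Reagents that add atoms: none
Why: Iminium-catalysed (organocatalytic) Diels–Alder reaction: the C12' alkyl terminus should direct the "ortho" orientation (C15' to the acrolein β-carbon), endo approach to the (E)-diene gives the cis C14/C12' ring, and the (5R)-catalyst shields one face of the iminium so that C14 and C12' both form S regardless of the remote labdane centres.

Step 8
Reactants: 10 cis-(14S,12'S)-cyclohexene carbaldehyde
Product: 11 cis-ethynylcyclohexene
Conditions: dimethyl (1-diazo-2-oxopropyl)phosphonate, K2CO3, MeOH/THF, 0 °C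
Reagents that add atoms: dimethyl (1-diazo-2-oxopropyl)phosphonate CC(=O)C(=[N+]=[N-])P(=O)(OC)OC
Why: Seyferth–Gilbert homologation with the Ohira–Bestmann reagent converts the aldehyde into the terminal alkyne under mild base at low temperature, which should leave the epimerisable cis C14 centre intact.

Step 9
Reactants: 12 (2E,6E)-farnesyl chloride
Product: 13 (2E,6E,10E)-12-chloro-2,6,10-trimethyldodeca-2,6,10-trien-1-ol
Conditions: SeO2 (cat.), t-BuOOH, salicylic acid (cat.), CH2Cl2, rt
Reagents that add atoms: selenium dioxide O=[Se]=O (catalytic oxygen carrier); tert-butyl hydroperoxide CC(C)(C)OO (terminal oxidant)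
Why: Catalytic SeO2 allylic oxidation should select the (E)-methyl of the terminal isopropylidene, the alkene next to the allylic chloride being deactivated.

Step 10
Reactants: 13 (2E,6E,10E)-12-chloro-2,6,10-trimethyldodeca-2,6,10-trien-1-ol
Product: 14 TBS ether of 13
Conditions: TBSCl, imidazole, CH2Cl2, 0 °C
Reagents that add atoms: tert-butyldimethylsilyl chloride CC(C)(C)[Si](C)(C)Cl
Why: Silylation of the primary allylic alcohol protects it from trimethylaluminium in step 11.

Step 11
Reactants: 11 cis-ethynylcyclohexene; 14 TBS ether of 13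
Product: 17 seco allylic alcohol (12E), via alkenyl(dimethyl)alane 15 (not isolated), via silyl ether 16 (not isolated)
Conditions: Me3Al, Cp2ZrCl2 (cat.), CH2Cl2, 0 °C→rt; then 14, Pd(PPh3)4 (5 mol %), THF, rt; HCl work-up; then TBAF, THF
Reagents that add atoms: trimethylaluminium C[Al](C)C
Why: Negishi zirconium-catalysed syn-carboalumination places CH3 on C13 and Al on C12 cis to it, Pd-catalysed coupling of the alkenylalane with the allylic chloride at its primary terminus retains both alkene geometries to give the 12E skipped diene, and fluoride then frees the allylic alcohol.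

Step 12
Reactants: 17 seco allylic alcohol
Product: 18 (3S,4S)-epoxy alcohol
Conditions: Ti(Oi-Pr)4, L-(+)-diethyl tartrate, t-BuOOH, 4 Å MS, CH2Cl2, −20 °C
Reagents that add atoms: tert-butyl hydroperoxide CC(C)(C)OO
Why: Sharpless asymmetric epoxidation is specific for the single allylic-alcohol alkene among six C=C bonds and, under reagent control by L-(+)-tartrate, should give the (3S,4S)-epoxide.

Step 13
Reactants: 18 (3S,4S)-epoxy alcohol
Product: 19 dimer 3β,18-diol 3'β,18'-acetonide
Conditions: Cp2TiCl2 (2.5 equiv), Mn dust, THF, rt, 5 mM; cold 1 M HCl work-up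
Reagents that add atoms: none
Why: Cp2Ti(III)Cl opens the epoxide homolytically at the C4–O bond; the tertiary C4 radical adds 6-endo-trig to C5 of the C5=C10 alkene (ring A), the resulting C10 radical adds 6-endo-trig to C9 of the C8=C9 alkene (ring B, closed last), and the tertiary C8 radical is captured by a second Ti(III) and loses a β-hydrogen from the C17 methyl to leave the exocyclic C8=C17 bond. The closest known reaction type is the titanocene(III)-mediated radical epoxypolyene cyclization (Nugent–RajanBabu epoxide opening followed by a terpene-type radical cascade). Both closures run through a chair–chair array of the (E)-alkenes, which gives the trans ring fusion (5α-H, 10β-CH3) and the equatorial C9 side chain (9α-H). The absolute sense of folding is dictated by the epoxide-derived C3 stereocentre, whose bulky O–Ti group takes the equatorial position, and at the planar C4 radical the larger Ti-bound oxymethyl group is expected to take the equatorial site anti to C2 and away from the axial C10 methyl, giving 4α-CH2OH. The step needs chemoselectivity over four other C=C bonds, secured because Ti(III) reacts only with the epoxide and the C8 radical can reach the C12=C13 bond only by 4-exo or 5-endo closure, and exo- over endocyclic alkene selectivity, secured by Ti-mediated hydride loss from the unhindered methyl.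

Step 14
Reactants: 19 dimer 3β,18-diol 3'β,18'-acetonide
Product: 20 dimer 3β,18,3'β,18'-tetraol
Conditions: AcOH/THF/H2O (3:1:1), 45 °C
Reagents that add atoms: none
Why: Mild aqueous acid hydrolysis of the isopropylidene acetal, under which the two exocyclic methylenes should not migrate.

Step 15
Reactants: 20 dimer 3β,18,3'β,18'-tetraol
Product: 21 bis(3,18-cyclic thionocarbonate)
Conditions: 1,1'-thiocarbonyldiimidazole, DMAP (cat.), THF, reflux
Reagents that add atoms: 1,1'-thiocarbonyldiimidazole S=C(n1ccnc1)n1ccnc1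
Why: Each 1,3-diol condenses with thiocarbonyldiimidazole to a six-membered cyclic thionocarbonate, which activates the secondary C3 and C3' oxygens for radical removal.

Step 16
Reactants: 21 bis(3,18-cyclic thionocarbonate)
Product: 23 target CNP0194625.1, via bis(S-tributylstannyl thiocarbonate) 22 (not isolated)
Conditions: Bu3SnH, AIBN (cat.), toluene, 100 °C; then NaOH, MeOH/H2O, rt
Reagents that add atoms: none
Why: Barton–McCombie-type radical deoxygenation: the stannyl radical adds to C=S, the ring should open toward the more stable secondary C3 (C3') radical, which is reduced to CH2, and the primary oxygen stays as an S-stannyl thiocarbonate that base hydrolysis converts into the free C18 (C18') alcohol.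

Compound list
1 | 3-methyl-2,5-dihydrothiophene 1,1-dioxide (3-methyl-3-sulfolene) | CC1=CCS(=O)(=O)C1 | starting material
2 | (2E,6E)-farnesyl bromide, (2E,6E)-1-bromo-3,7,11-trimethyldodeca-2,6,10-triene | BrC/C=C(\C)CC/C=C(\C)CCC=C(C)C | starting material
3 | 3-methyl-2-[(2E,6E)-3,7,11-trimethyldodeca-2,6,10-trien-1-yl]-2,5-dihydrothiophene 1,1-dioxide (racemic at C2) | CC1=CCS(=O)(=O)C1C/C=C(\C)CC/C=C(\C)CCC=C(C)C | intermediate
4 | 2-[(2E,6E,10E)-12-hydroxy-3,7,11-trimethyldodeca-2,6,10-trien-1-yl]-3-methyl-2,5-dihydrothiophene 1,1-dioxide (racemic at C2) | CC1=CCS(=O)(=O)C1C/C=C(\C)CC/C=C(\C)CC/C=C(\C)CO | intermediate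
5 | (2E,6E,10E,13E)-2,6,10,14-tetramethylhexadeca-2,6,10,13,15-pentaen-1-ol | OC/C(C)=C/CC/C(C)=C/CC/C(C)=C/C/C=C(C)/C=C | intermediate
6 | [(2S,3S)-2-methyl-3-[(3E,7E,10E)-3,7,11-trimethyltrideca-3,7,10,12-tetraen-1-yl]oxiran-2-yl]methanol | OC[C@]1(C)O[C@H]1CC/C(C)=C/CC/C(C)=C/C/C=C(C)/C=C | intermediate
7 | labda-8(17),12E,14-triene-3β,18-diol (3S; 5α-H, 9α-H, 10β-CH3; 4α-CH2OH equatorial, 4β-CH3) | C=C/C(C)=C/C[C@H]1C(=C)CC[C@H]2[C@](C)(CO)[C@@H](O)CC[C@]12C | intermediate
8 | 3β,18-O-isopropylidene acetal of 7 | C=C/C(C)=C/C[C@H]1C(=C)CC[C@H]2[C@]3(C)COC(C)(C)O[C@H]3CC[C@]12C | intermediate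
9 | acrolein (prop-2-enal) | C=CC=O | starting material
10 | cis-(1S,2S)-3-methylcyclohex-3-ene-1-carbaldehyde whose C2 carries the C11'H2 arm of the 3'β,18'-O-isopropylidene-8'(17')-labdene bicycle (ring carbons C14 and C12' both S) | O=C[C@H]1CCC=C(C)[C@H]1C[C@H]1C(=C)CC[C@H]2[C@]3(C)COC(C)(C)O[C@H]3CC[C@]12C | intermediate
11 | alkyne analogue of 10 (C≡CH in place of CHO; C14 and C12' unchanged, cis) | C#C[C@H]1CCC=C(C)[C@H]1C[C@H]1C(=C)CC[C@H]2[C@]3(C)COC(C)(C)O[C@H]3CC[C@]12C | intermediate
12 | (2E,6E)-farnesyl chloride, (2E,6E)-1-chloro-3,7,11-trimethyldodeca-2,6,10-triene | ClC/C=C(\C)CC/C=C(\C)CCC=C(C)C | starting material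
13 | (2E,6E,10E)-12-chloro-2,6,10-trimethyldodeca-2,6,10-trien-1-ol | ClC/C=C(\C)CC/C=C(\C)CC/C=C(\C)CO | intermediate
14 | tert-butyldimethylsilyl ether of 13 | ClC/C=C(\C)CC/C=C(\C)CC/C=C(\C)CO[Si](C)(C)C(C)(C)C | intermediate
15 | (E)-alkenyl(dimethyl)alane from 11 (Al on C12, new CH3 on C13, cis to each other) | C[Al](C)/C=C(\C)[C@H]1CCC=C(C)[C@H]1C[C@H]1C(=C)CC[C@H]2[C@]3(C)COC(C)(C)O[C@H]3CC[C@]12C | intermediate (not isolated)
16 | tert-butyldimethylsilyl ether of 17 | CC(C)(C)[Si](C)(C)OC/C(C)=C/CC/C(C)=C/CC/C(C)=C/C/C=C(\C)[C@H]1CCC=C(C)[C@H]1C[C@H]1C(=C)CC[C@H]2[C@]3(C)COC(C)(C)O[C@H]3CC[C@]12C | intermediate (not isolated)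
17 | seco allylic alcohol: (3E,5(10)E,8E,12E)-tetraene chain C18(OH)–C4=C3…C8=C9–C11–C12=C13(CH3) attached at C13 to C14 of the cis-(14S,12'S)-cyclohexene, right half as in 8 | OC/C(C)=C/CC/C(C)=C/CC/C(C)=C/C/C=C(\C)[C@H]1CCC=C(C)[C@H]1C[C@H]1C(=C)CC[C@H]2[C@]3(C)COC(C)(C)O[C@H]3CC[C@]12C | intermediate
18 | (3S,4S)-3,4-epoxide of 17 [(2S,3S)-oxiranylmethanol terminus] | OC[C@]1(C)O[C@H]1CC/C(C)=C/CC/C(C)=C/C/C=C(\C)[C@H]1CCC=C(C)[C@H]1C[C@H]1C(=C)CC[C@H]2[C@]3(C)COC(C)(C)O[C@H]3CC[C@]12C | intermediate
19 | dimer with left half 3β,18-diol (8(17)-ene, 5α-H, 9α-H, 10β-CH3, 4α-CH2OH) and right half 3'β,18'-O-isopropylidene | C=C1CC[C@H]2[C@](C)(CO)[C@@H](O)CC[C@]2(C)[C@H]1C/C=C(\C)[C@H]1CCC=C(C)[C@H]1C[C@H]1C(=C)CC[C@H]2[C@]3(C)COC(C)(C)O[C@H]3CC[C@]12C | intermediate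
20 | dimer 3β,18,3'β,18'-tetraol | C=C1CC[C@H]2[C@](C)(CO)[C@@H](O)CC[C@]2(C)[C@H]1C/C=C(\C)[C@H]1CCC=C(C)[C@H]1C[C@H]1C(=C)CC[C@H]2[C@](C)(CO)[C@@H](O)CC[C@]12C | intermediate
21 | dimer bis(3,18- and 3',18'-cyclic thionocarbonate) | C=C1CC[C@H]2[C@]3(C)COC(=S)O[C@H]3CC[C@]2(C)[C@H]1C/C=C(\C)[C@H]1CCC=C(C)[C@H]1C[C@H]1C(=C)CC[C@H]2[C@]3(C)COC(=S)O[C@H]3CC[C@]12C | intermediate
22 | 3,3'-dideoxy dimer bearing O-C(=O)-S-SnBu3 on C18 and C18' | C=C1CC[C@H]2[C@](C)(COC(=O)S[Sn](CCCC)(CCCC)CCCC)CCC[C@]2(C)[C@H]1C/C=C(\C)[C@H]1CCC=C(C)[C@H]1C[C@H]1C(=C)CC[C@H]2[C@](C)(COC(=O)S[Sn](CCCC)(CCCC)CCCC)CCC[C@]12C | intermediate (not isolated)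
23 | CNP0194625.1, endo Diels–Alder dimer of labda-8(17),12E,14-trien-18-ol (both decalins 5α-H, 9α-H, 10β-CH3, 4α-CH2OH; cyclohexene C14 and C12' cis, both S; 12E) | C=C1CC[C@H]2[C@](C)(CO)CCC[C@]2(C)[C@H]1C/C=C(\C)[C@H]1CCC=C(C)[C@H]1C[C@H]1C(=C)CC[C@H]2[C@](C)(CO)CCC[C@]12C | target

Total step count: 16. Longest linear sequence: 14 steps (steps 1–8 and 11–16; steps 9–10 make the second C15 building block).

Steps most likely to fail

1. Step 13 (key cyclization). The planar C4 radical may not discriminate well between CH2OH and CH3 for the equatorial site, so C4 epimers could form. The C4 radical may also be reduced or eliminated before ring A closes. Hydride loss may occur into the ring and give endocyclic alkenes. The fallback moves from the radical to the cation–olefin manifold, where the C4–O bond is broken with inversion in concert with C4–C5 bond formation, so that the C4 configuration follows stereospecifically from the (E)-alkene. It sets out from 18: acetylation (Ac2O, pyridine) gives the epoxy acetate F1; MeAlCl2 in CH2Cl2 at −78 °C should close both rings to the 3β-hydroxy 18-acetate F2 (the alkene isomers would have to be separated here); K2CO3 in MeOH removes the acetate and the route is rejoined at 19.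

2. Step 7 (Diels–Alder). The C13' methyl opposes the C12' alkyl group in directing the diene, so regiocontrol may be incomplete. Endo/exo leakage is possible. The labdane substituent may partly override the facial control of the catalyst. The lipophilic diene may also react slowly in the aqueous medium. The fallback replaces catalyst control by auxiliary control under Lewis-acid activation. It sets out from 8: (R)-3-acryloyl-4-benzyloxazolidin-2-one with Et2AlCl in CH2Cl2 at −78 °C (chelated dienophile, endo addition anti to the benzyl group) should give the N-acyl oxazolidinone adduct F3; LiBH4 cleaves the auxiliary to the primary alcohol F4; Dess–Martin oxidation rejoins the route at 10.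

3. Step 16 (double deoxygenation). The thionocarbonate radical may fragment toward the primary C18–O bond, which would remove the wrong oxygen, or ring opening may stall. The fallback differentiates the hydroxyls by protection instead of relying on the direction of fragmentation. It sets out from 20: TBSCl and imidazole silylate only the two primary hydroxyls to give the 18,18'-bis-silyl ether diol F5; NaH, CS2 and MeI convert the two secondary 3β-hydroxyls into the bis(S-methyl xanthate) F6; Bu3SnH with AIBN gives the 3,3'-dideoxy bis-silyl ether F7; TBAF then delivers 23.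

Further compounds
F1 | step 13 | 18-O-acetyl derivative of epoxy alcohol 18 | CC(=O)OC[C@]1(C)O[C@H]1CC/C(C)=C/CC/C(C)=C/C/C=C(\C)[C@H]1CCC=C(C)[C@H]1C[C@H]1C(=C)CC[C@H]2[C@]3(C)COC(C)(C)O[C@H]3CC[C@]12C
F2 | step 13 | 18-O-acetyl derivative of 19 (3β-hydroxy 18-acetate) | C=C1CC[C@H]2[C@](C)(COC(C)=O)[C@@H](O)CC[C@]2(C)[C@H]1C/C=C(\C)[C@H]1CCC=C(C)[C@H]1C[C@H]1C(=C)CC[C@H]2[C@]3(C)COC(C)(C)O[C@H]3CC[C@]12C
F3 | step 7 | N-acyl (R)-4-benzyloxazolidin-2-one Diels–Alder adduct (imide analogue of 10) | O=C([C@H]1CCC=C(C)[C@H]1C[C@H]1C(=C)CC[C@H]2[C@]3(C)COC(C)(C)O[C@H]3CC[C@]12C)N1[C@H](Cc2ccccc2)COC1=O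
F4 | step 7 | primary alcohol analogue of 10 (CH2OH in place of CHO) | OC[C@H]1CCC=C(C)[C@H]1C[C@H]1C(=C)CC[C@H]2[C@]3(C)COC(C)(C)O[C@H]3CC[C@]12C
F5 | step 16 | 18,18'-bis-O-TBS ether of tetraol 20 | C=C1CC[C@H]2[C@](C)(CO[Si](C)(C)C(C)(C)C)[C@@H](O)CC[C@]2(C)[C@H]1C/C=C(\C)[C@H]1CCC=C(C)[C@H]1C[C@H]1C(=C)CC[C@H]2[C@](C)(CO[Si](C)(C)C(C)(C)C)[C@@H](O)CC[C@]12C
F6 | step 16 | 3,3'-bis(S-methyl xanthate) of F5 | C=C1CC[C@H]2[C@](C)(CO[Si](C)(C)C(C)(C)C)[C@@H](OC(=S)SC)CC[C@]2(C)[C@H]1C/C=C(\C)[C@H]1CCC=C(C)[C@H]1C[C@H]1C(=C)CC[C@H]2[C@](C)(CO[Si](C)(C)C(C)(C)C)[C@@H](OC(=S)SC)CC[C@]12C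
F7 | step 16 | 18,18'-bis-O-TBS ether of target 23 | C=C1CC[C@H]2[C@](C)(CO[Si](C)(C)C(C)(C)C)CCC[C@]2(C)[C@H]1C/C=C(\C)[C@H]1CCC=C(C)[C@H]1C[C@H]1C(=C)CC[C@H]2[C@](C)(CO[Si](C)(C)C(C)(C)C)CCC[C@]12C
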